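The oxolane is numbered O1/C6–C9, counting chain atoms C1–C19 from the pentyl methyl, and C10 bears the laurate. The plan breaks O1–C6. The oxolane derives from a δ-lactone (O1, C5 carbonyl, C6–C9) with a C6 triflate and a cis C7 silyl ether, both oxygens coming from one osmylation. Methanolysis at C5 frees the C9 alkoxide, which displaces the triflate with inversion. One operation thus contracts the six-membered ring to the five-membered one, sets C6 and turns C5 into the exocyclic ester from which the pentyl chain grows. The feature used is the 1,4-placement of the C9 oxygen and C6, beside oxygenated C7.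

Key step: step 6

Remark: the α-hydroxyl (C6–OH) of diol 7 is assumed to be the more reactive one toward Tf2O, as is usual for 2,3-dihydroxy lactones; triflates 8 and 13 are taken on directly after a cold work-up but count as isolated compounds.

Step 1
Reactants: 1 (R)-benzyl glycidyl ether; 2 ethyl propiolate
Product: 4 ethyl (5R)-6-(benzyloxy)-5-hydroxyhex-2-ynoate, via ethyl 3-lithiopropiolate 3 (not isolated)
Conditions: 2, n-BuLi, THF, −78 °C; BF3·OEt2, then 1, −78 °C; aq NH4Cl
Reagents that add atoms: none
Why: Yamaguchi–Hirao alkynylation, in which the BF3-activated oxirane is opened by the lithium acetylide at its unsubstituted carbon (SN2), so the existing stereocentre (future C9) is not touched and the low temperature keeps the propiolate anion from self-condensing.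

Step 2
Reactants: 4 ethyl (5R)-6-(benzyloxy)-5-hydroxyhex-2-ynoate
Product: 6 (6R)-6-(benzyloxymethyl)-5,6-dihydro-2H-pyran-2-one, via Z-hydroxy enoate 5 (not isolated)
Conditions: H2 (1 atm), Lindlar catalyst, quinoline, EtOAc, rt; filter; then p-TsOH (cat.), toluene, 60 °C
Reagents that add atoms: none
Why: Lindlar semi-hydrogenation delivers hydrogen syn to give the Z-enoate, the only geometry in which the C9 hydroxyl reaches the ester, so acid-catalysed lactonisation closes the dihydropyranone with loss of ethanol while the poisoned catalyst leaves the benzyl ether alone.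

Step 3
Reactants: 6 (6R)-6-(benzyloxymethyl)-5,6-dihydro-2H-pyran-2-one
Product: 7 (3S,4S,6R)-6-(benzyloxymethyl)-3,4-dihydroxyoxan-2-one
Conditions: OsO4 (cat.), NMO, acetone/H2O, 0 °C → rt; aq Na2SO3
Reagents that add atoms: osmium tetroxide O=[Os](=O)(=O)=O (catalytic carrier of both oxygens); N-methylmorpholine N-oxide C[N+]1([O-])CCOCC1; water O
Why: Upjohn dihydroxylation, in which OsO4 adds suprafacially to the C6=C7 bond from the ring face opposite the C9 substituent and the pseudo-axial C8–H, so C6 and C7 are both set by substrate control, cis to each other and trans to CH2OBn (3S,4S).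

Step 4
Reactants: 7 (3S,4S,6R)-6-(benzyloxymethyl)-3,4-dihydroxyoxan-2-one
Product: 8 (3S,4S,6R)-6-(benzyloxymethyl)-4-hydroxy-2-oxooxan-3-yl trifluoromethanesulfonate
Conditions: Tf2O (1.05 equiv), pyridine, CH2Cl2, −40 °C; cold aqueous work-up
Reagents that add atoms: trifluoromethanesulfonic anhydride O=S(=O)(OS(=O)(=O)C(F)(F)F)C(F)(F)F
Why: Regioselective O-sulfonylation, in which the C6 hydroxyl next to the lactone carbonyl is the more acidic and more reactive of the two, so one equivalent of anhydride at low temperature should esterify it preferentially, as in the α-selective sulfonylation of 2,3-dihydroxy esters and aldonolactones, with no stereocentre changed.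

Step 5
Reactants: 8 (3S,4S,6R)-6-(benzyloxymethyl)-4-hydroxy-2-oxooxan-3-yl trifluoromethanesulfonate
Product: 9 (3S,4S,6R)-6-(benzyloxymethyl)-4-(tert-butyldimethylsilyloxy)-2-oxooxan-3-yl trifluoromethanesulfonate
Conditions: TBSOTf, 2,6-lutidine, CH2Cl2, −78 → −20 °C
Reagents that add atoms: tert-butyldimethylsilyl trifluoromethanesulfonate CC(C)(C)[Si](C)(C)OS(=O)(=O)C(F)(F)F
Why: Silyl ether formation with a silyl triflate and a hindered, non-nucleophilic base caps the C7 hydroxyl at low temperature without displacing or eliminating the neighbouring triflate, and the silyl group later keeps C7–O from closing an oxirane.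

Step 6
Reactants: 9 (3S,4S,6R)-6-(benzyloxymethyl)-4-(tert-butyldimethylsilyloxy)-2-oxooxan-3-yl trifluoromethanesulfonate
Product: 11 methyl (2R,3S,5R)-5-(benzyloxymethyl)-3-(tert-butyldimethylsilyloxy)oxolane-2-carboxylate, via open-chain alkoxide triflate 10 (not isolated)
Conditions: K2CO3 (1.5 equiv), dry MeOH, −20 → 0 °C; AcOH quench
Reagents that add atoms: methanol CO
Why: Methoxide generated by K2CO3 in methanol adds to the lactone carbonyl C5, which the α-triflyloxy group makes more electrophilic, and acyl–oxygen cleavage frees the C9 alkoxide of open-chain ester 10. That alkoxide attacks C6 from the side opposite the triflate in an intramolecular SN2 step, forming O1–C6 and the oxolane by a 5-exo-tet closure. The closest known reaction type is the base-induced contraction of aldono-δ-lactone 2-O-triflates to tetrahydrofuran-2-carboxylates. C6 is the only new stereocentre and is fixed by the inversion itself: the (6S)-triflate, cis to C7–O, gives the ester-bearing carbon with CO2Me cis to the C7 silyloxy group and trans to the C9 CH2OBn group, as the target requires. Substitution must outrun loss of triflic acid, α-epimerisation and oxirane formation; the fast five-membered closure with a weak base at low temperature answers the first two, and the silyl ether on the cis C7 oxygen removes the third. The reaction is quenched with acetic acid as soon as 9 is consumed so that the kinetic 2,3-cis ester is not equilibrated.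

Step 7
Reactants: 11 methyl (2R,3S,5R)-5-(benzyloxymethyl)-3-(tert-butyldimethylsilyloxy)oxolane-2-carboxylate
Product: 12 [(2S,3S,5R)-5-(benzyloxymethyl)-3-(tert-butyldimethylsilyloxy)oxolan-2-yl]methanol
Conditions: LiBH4, THF, 0 °C → rt
Reagents that add atoms: none
Why: Borohydride reduction of the α-alkoxy ester gives the C5 primary alcohol, the silyl and benzyl ethers being inert and the fast reduction removing the epimerisable ester before C6 can invert.

Step 8
Reactants: 12 [(2S,3S,5R)-5-(benzyloxymethyl)-3-(tert-butyldimethylsilyloxy)oxolan-2-yl]methanol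
Product: 13 [(2S,3S,5R)-5-(benzyloxymethyl)-3-(tert-butyldimethylsilyloxy)oxolan-2-yl]methyl trifluoromethanesulfonate
Conditions: Tf2O, 2,6-lutidine, CH2Cl2, −78 °C; short silica pad, used at once
Reagents that add atoms: trifluoromethanesulfonic anhydride O=S(=O)(OS(=O)(=O)C(F)(F)F)C(F)(F)F
Why: Standard triflation of a primary alcohol with a hindered pyridine base at −78 °C, with the 2,5-trans ring keeping the benzyloxy oxygen out of reach of C5.

Step 9
Reactants: 13 [(2S,3S,5R)-5-(benzyloxymethyl)-3-(tert-butyldimethylsilyloxy)oxolan-2-yl]methyl trifluoromethanesulfonate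
Product: 14 tert-butyl{[(2S,3S,5R)-5-(benzyloxymethyl)-2-pentyloxolan-3-yl]oxy}dimethylsilane
Conditions: n-BuMgCl, CuBr·SMe2 (cat.), Et2O/THF, −40 → 0 °C
Reagents that add atoms: n-butylmagnesium chloride CCCC[Mg]Cl
Why: Copper-catalysed sp3–sp3 cross-coupling of a primary triflate with a Grignard reagent, in which the butylcuprate formed in the flask displaces the C5 triflate by SN2 and completes the pentyl chain without touching C6.

Step 10
Reactants: 14 tert-butyl{[(2S,3S,5R)-5-(benzyloxymethyl)-2-pentyloxolan-3-yl]oxy}dimethylsilane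
Product: 15 [(2R,4S,5S)-4-(tert-butyldimethylsilyloxy)-5-pentyloxolan-2-yl]methanol
Conditions: H2 (1 atm), 10% Pd/C, EtOAc, rt
Reagents that add atoms: none
Why: Catalytic hydrogenolysis cleaves the benzyl ether to the C10 primary alcohol, the silyl ether being stable in ethyl acetate and the step being placed before the terminal alkene enters.

Step 11
Reactants: 15 [(2R,4S,5S)-4-(tert-butyldimethylsilyloxy)-5-pentyloxolan-2-yl]methanol
Product: 16 (2R,4S,5S)-4-(tert-butyldimethylsilyloxy)-5-pentyloxolane-2-carbaldehyde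
Conditions: Dess–Martin periodinane, NaHCO3, CH2Cl2, 0 °C → rt; used crude
Reagents that add atoms: none
Why: Dess–Martin oxidation under bicarbonate buffer stops at the α-alkoxy aldehyde and is mild enough to leave the C9 centre unepimerised.

Step 12
Reactants: 16 (2R,4S,5S)-4-(tert-butyldimethylsilyloxy)-5-pentyloxolane-2-carbaldehyde; 17 9-bromonon-1-ene
Product: 19 (1R)-1-[(2R,4S,5S)-4-(tert-butyldimethylsilyloxy)-5-pentyloxolan-2-yl]dec-9-en-1-ol, via non-8-enylmagnesium bromide 18 (not isolated)
Conditions: 17, Mg, I2 (cat.), Et2O, reflux; 16, MgBr2·OEt2, CH2Cl2, −78 °C, then 18, −78 → −40 °C; aq NH4Cl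
Reagents that add atoms: none
Why: Chelation-controlled (Cram-chelate) Grignard addition, in which Mg(II) ties the carbonyl oxygen to ring oxygen O1 and the non-8-enyl group adds from the side of the small C9–H, so C10 should be set R (threo to C9), 18 being made from 17 by magnesium insertion beforehand.

Step 13
Reactants: 19 (1R)-1-[(2R,4S,5S)-4-(tert-butyldimethylsilyloxy)-5-pentyloxolan-2-yl]dec-9-en-1-ol; 20 lauroyl chloride
Product: 21 (1R)-1-[(2R,4S,5S)-4-(tert-butyldimethylsilyloxy)-5-pentyloxolan-2-yl]dec-9-en-1-yl dodecanoate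
Conditions: 20, Et3N, DMAP (cat.), CH2Cl2, 0 °C → rt
Reagents that add atoms: none
Why: DMAP-catalysed O-acylation of the only free hydroxyl by the acid chloride gives the laurate with retention at C10.

Step 14
Reactants: 21 (1R)-1-[(2R,4S,5S)-4-(tert-butyldimethylsilyloxy)-5-pentyloxolan-2-yl]dec-9-en-1-yl dodecanoate
Product: 22 (1R)-1-[(2R,4S,5S)-4-hydroxy-5-pentyloxolan-2-yl]dec-9-en-1-yl dodecanoate (CNP0219213.1)
Conditions: HF·pyridine, pyridine, THF, 0 °C → rt
Reagents that add atoms: none
Why: Fluoride-mediated desilylation under buffered, non-basic conditions cleaves the Si–O bond without hydrolysing or shifting the laurate (C7–OH is trans to and remote from C10–O) and without affecting the alkene.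

Compound list
1 | (R)-benzyl glycidyl ether | C(c1ccccc1)OC[C@H]1CO1 | starting material
2 | ethyl propiolate | C#CC(=O)OCC | starting material
3 | ethyl 3-lithiopropiolate | [Li]C#CC(=O)OCC | intermediate
4 | ethyl (5R)-6-(benzyloxy)-5-hydroxyhex-2-ynoate | C(c1ccccc1)OC[C@H](O)CC#CC(=O)OCC | intermediate
5 | ethyl (2Z,5R)-6-(benzyloxy)-5-hydroxyhex-2-enoate | C(c1ccccc1)OC[C@H](O)C/C=C\C(=O)OCC | intermediate
6 | (6R)-6-(benzyloxymethyl)-5,6-dihydro-2H-pyran-2-one | C(c1ccccc1)OC[C@H]1CC=CC(=O)O1 | intermediate
7 | (3S,4S,6R)-6-(benzyloxymethyl)-3,4-dihydroxyoxan-2-one | C(c1ccccc1)OC[C@H]1C[C@H](O)[C@H](O)C(=O)O1 | intermediate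
8 | (3S,4S,6R)-6-(benzyloxymethyl)-4-hydroxy-2-oxooxan-3-yl trifluoromethanesulfonate | C(c1ccccc1)OC[C@H]1C[C@H](O)[C@H](OS(=O)(=O)C(F)(F)F)C(=O)O1 | intermediate
9 | (3S,4S,6R)-6-(benzyloxymethyl)-4-(tert-butyldimethylsilyloxy)-2-oxooxan-3-yl trifluoromethanesulfonate | C(c1ccccc1)OC[C@H]1C[C@H](O[Si](C)(C)C(C)(C)C)[C@H](OS(=O)(=O)C(F)(F)F)C(=O)O1 | intermediate
10 | methyl (2S,3S,5R)-6-(benzyloxy)-3-(tert-butyldimethylsilyloxy)-5-hydroxy-2-(trifluoromethylsulfonyloxy)hexanoate (present as its potassium alkoxide) | C(c1ccccc1)OC[C@H](O)C[C@H](O[Si](C)(C)C(C)(C)C)[C@H](OS(=O)(=O)C(F)(F)F)C(=O)OC | intermediate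
11 | methyl (2R,3S,5R)-5-(benzyloxymethyl)-3-(tert-butyldimethylsilyloxy)oxolane-2-carboxylate | C(c1ccccc1)OC[C@H]1C[C@H](O[Si](C)(C)C(C)(C)C)[C@H](C(=O)OC)O1 | intermediate
12 | [(2S,3S,5R)-5-(benzyloxymethyl)-3-(tert-butyldimethylsilyloxy)oxolan-2-yl]methanol | C(c1ccccc1)OC[C@H]1C[C@H](O[Si](C)(C)C(C)(C)C)[C@H](CO)O1 | intermediate
13 | [(2S,3S,5R)-5-(benzyloxymethyl)-3-(tert-butyldimethylsilyloxy)oxolan-2-yl]methyl trifluoromethanesulfonate | C(c1ccccc1)OC[C@H]1C[C@H](O[Si](C)(C)C(C)(C)C)[C@H](COS(=O)(=O)C(F)(F)F)O1 | intermediate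
14 | tert-butyl{[(2S,3S,5R)-5-(benzyloxymethyl)-2-pentyloxolan-3-yl]oxy}dimethylsilane | C(c1ccccc1)OC[C@H]1C[C@H](O[Si](C)(C)C(C)(C)C)[C@H](CCCCC)O1 | intermediate
15 | [(2R,4S,5S)-4-(tert-butyldimethylsilyloxy)-5-pentyloxolan-2-yl]methanol | OC[C@H]1C[C@H](O[Si](C)(C)C(C)(C)C)[C@H](CCCCC)O1 | intermediate
16 | (2R,4S,5S)-4-(tert-butyldimethylsilyloxy)-5-pentyloxolane-2-carbaldehyde | O=C[C@H]1C[C@H](O[Si](C)(C)C(C)(C)C)[C@H](CCCCC)O1 | intermediate
17 | 9-bromonon-1-ene | C=CCCCCCCCBr | starting material
18 | non-8-enylmagnesium bromide | C=CCCCCCCC[Mg]Br | intermediate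
19 | (1R)-1-[(2R,4S,5S)-4-(tert-butyldimethylsilyloxy)-5-pentyloxolan-2-yl]dec-9-en-1-ol | C=CCCCCCCC[C@@H](O)[C@H]1C[C@H](O[Si](C)(C)C(C)(C)C)[C@H](CCCCC)O1 | intermediate
20 | lauroyl chloride (dodecanoyl chloride) | CCCCCCCCCCCC(=O)Cl | starting material
21 | (1R)-1-[(2R,4S,5S)-4-(tert-butyldimethylsilyloxy)-5-pentyloxolan-2-yl]dec-9-en-1-yl dodecanoate | C=CCCCCCCC[C@@H](OC(=O)CCCCCCCCCCC)[C@H]1C[C@H](O[Si](C)(C)C(C)(C)C)[C@H](CCCCC)O1 | intermediate
22 | (1R)-1-[(2R,4S,5S)-4-hydroxy-5-pentyloxolan-2-yl]dec-9-en-1-yl dodecanoate (CNP0219213.1) | C=CCCCCCCC[C@@H](OC(=O)CCCCCCCCCCC)[C@H]1C[C@H](O)[C@H](CCCCC)O1 | target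

Total step count: 14.
Longest linear sequence: 14 steps (1 → 22); the Grignard reagent 18 is prepared within step 12.

Steps most likely to fail

Step 6 (ring contraction). What may go wrong is loss of triflic acid across C6–C7, equilibration of the kinetic 2,3-cis ester at C6, or a 1,3-silyl shift from O7 to the C9 alkoxide that frees O7 for oxirane closure, each in competition with the 5-exo displacement. The fallback sets out from 7 and uses the known cyclisation of hydroxy cyclic sulfates, which needs neither a triflate nor a silyl ether at the closing stage. Thionyl chloride and triethylamine (CH2Cl2, 0 °C) should give the C6/C7 cyclic sulfite F1, which RuCl3 (cat.)/NaIO4 in MeCN/H2O oxidises to the cyclic sulfate F2. K2CO3 in methanol opens the lactone at C5, and the C9 alkoxide opens the cyclic sulfate at C6 (5-exo-tet, inversion) to the potassium C7 sulfate monoester F3. Catalytic H2SO4 in wet THF hydrolyses this to the hydroxy ester F4, and TBSCl/imidazole in DMF brings the sequence back to 11.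

Step 4 (mono-triflation of the diol). What may go wrong is sulfonylation at the C7 hydroxyl or at both hydroxyls, and decomposition of the hydroxy triflate during work-up. The fallback sets out from 7 and differentiates the two oxygens with stable, separable silyl ethers before any triflate is made. TESCl/imidazole (DMF, −30 °C) should silylate the more acidic C6 hydroxyl to give the C6 triethylsilyl ether F5. TBSOTf/2,6-lutidine then gives the C6-TES/C7-TBS bis-silyl ether F6, and buffered HF·pyridine (THF, 0 °C) removes only the triethylsilyl group to give the C6 alcohol F7. Tf2O/pyridine at −40 °C then triflates the single free hydroxyl, and the route is rejoined at 9 with the key step unchanged.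

Step 12 (Grignard addition). What may go wrong is poor facial selectivity, with the open Felkin pathway competing against the chelate, and enolisation of the α-alkoxy aldehyde. The fallback sets out from 16 and fixes C10 by hydride delivery instead of C–C bond formation. Addition of 18 in THF at −78 °C without a chelating additive gives 19 together with its C10 epimer F8. Dess–Martin oxidation of the mixture gives the single ketone F9. L-Selectride (THF, −78 °C) reduces it under Felkin–Anh control, hydride arriving anti to the C9–O1 bond, which should give the threo alcohol and return the route to 19.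

Further compounds
F1 | step 6 | (3S,4S,6R)-6-(benzyloxymethyl)-3,4-(sulfinyldioxy)oxan-2-one (cyclic sulfite of 7, either configuration at sulfur) | C(c1ccccc1)OC[C@H]1C[C@@H]2OS(=O)O[C@@H]2C(=O)O1
F2 | step 6 | (3S,4S,6R)-6-(benzyloxymethyl)-3,4-(sulfonyldioxy)oxan-2-one (cyclic sulfate of 7) | C(c1ccccc1)OC[C@H]1C[C@@H]2OS(=O)(=O)O[C@@H]2C(=O)O1
F3 | step 6 | potassium (2R,3S,5R)-5-(benzyloxymethyl)-2-(methoxycarbonyl)oxolan-3-yl sulfate | C(c1ccccc1)OC[C@H]1C[C@H](OS(=O)(=O)[O-])[C@H](C(=O)OC)O1.[K+]
F4 | step 6 | methyl (2R,3S,5R)-5-(benzyloxymethyl)-3-hydroxyoxolane-2-carboxylate | C(c1ccccc1)OC[C@H]1C[C@H](O)[C@H](C(=O)OC)O1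
F5 | step 4 | (3S,4S,6R)-6-(benzyloxymethyl)-4-hydroxy-3-(triethylsilyloxy)oxan-2-one | C(c1ccccc1)OC[C@H]1C[C@H](O)[C@H](O[Si](CC)(CC)CC)C(=O)O1
F6 | step 4 | (3S,4S,6R)-6-(benzyloxymethyl)-4-(tert-butyldimethylsilyloxy)-3-(triethylsilyloxy)oxan-2-one | C(c1ccccc1)OC[C@H]1C[C@H](O[Si](C)(C)C(C)(C)C)[C@H](O[Si](CC)(CC)CC)C(=O)O1
F7 | step 4 | (3S,4S,6R)-6-(benzyloxymethyl)-4-(tert-butyldimethylsilyloxy)-3-hydroxyoxan-2-one | C(c1ccccc1)OC[C@H]1C[C@H](O[Si](C)(C)C(C)(C)C)[C@H](O)C(=O)O1
F8 | step 12 | (1S)-1-[(2R,4S,5S)-4-(tert-butyldimethylsilyloxy)-5-pentyloxolan-2-yl]dec-9-en-1-ol | C=CCCCCCCC[C@H](O)[C@H]1C[C@H](O[Si](C)(C)C(C)(C)C)[C@H](CCCCC)O1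
F9 | step 12 | 1-[(2R,4S,5S)-4-(tert-butyldimethylsilyloxy)-5-pentyloxolan-2-yl]dec-9-en-1-one | C=CCCCCCCCC(=O)[C@H]1C[C@H](O[Si](C)(C)C(C)(C)C)[C@H](CCCCC)O1
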